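**Retrosynthetic overview** (side-chain carbons are numbered C1'–C13' outward from C2 of the chroman)

1. The target is the desilylated form of its 6-O-TBS ether, which is cut at C2'–C3'. The bond is made by a Ni-electrocatalytic doubly decarboxylative C(sp3)–C(sp3) coupling of two N-hydroxyphthalimide esters, so two carboxyl-derived carbons of like polarity are joined as radicals and both carboxyl carbons leave as CO2.
2. Enabling feature: C2' and C3' are both unbranched CH2 carbons. C2' is insulated by C1' from the quaternary C2 of the chroman ring (O1–C2–C3–C4–C4a–C8a), and C3' is the CH2 next to the C4' methine. Each can therefore be the α-carbon of a carboxylic acid, both radicals are primary, no stereocentre sits on a reacting carbon, and the only C=C (C12'=C13') is nine bonds from C3'.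
3. Chroman half: 3-(chroman-2-yl)propanoic acid from (S)-Trolox (C2 from the chiral pool) by ester half-reduction, Wittig two-carbon extension and hydrogenation.
4. Chain half: (3R,7S)-3,7,11-trimethyldodec-11-enoic acid from (R)-β-butyrolactone (C4', SN2 with inversion), (S)-citronellyl bromide (C8') and methallylmagnesium chloride (C11'–C13' with the alkene in place).
5. Rings: no ring is formed in the route; the chroman bicycle is carried intact from (S)-Trolox.

Key step: step 12

Assumption: the S descriptor at C8' arises only because the isopropenyl terminus changes the CIP ranking; spatially all three centres match natural α-tocopherol. Commercial (S)-Trolox, (S)-citronellyl bromide and (R)-β-butyrolactone are taken as enantiomerically pure (TBS = tert-butyldimethylsilyl).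

**Step 1**
Reactants: 1 (S)-Trolox, (2S)-6-hydroxy-2,5,7,8-tetramethylchromane-2-carboxylic acid
Product: 2 methyl (2S)-6-hydroxy-2,5,7,8-tetramethylchromane-2-carboxylate
Conditions: MeOH, H2SO4 (cat.), reflux, N2
Reagents that add atoms: methanol, CO
Why: Fischer esterification; C2 is quaternary and has no α-hydrogen, so its configuration cannot be lost.

**Step 2**
Reactants: 2 methyl (2S)-6-hydroxy-2,5,7,8-tetramethylchromane-2-carboxylate
Product: 3 methyl (2S)-6-(tert-butyldimethylsilyloxy)-2,5,7,8-tetramethylchromane-2-carboxylate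
Conditions: TBSCl, imidazole, DMF, 50 °C
Reagents that add atoms: tert-butyldimethylsilyl chloride, CC(C)(C)[Si](C)(C)Cl
Why: Imidazole-promoted silylation of the hindered phenol; the silyl ether prevents the 6-hydroxychroman from acting as a hydrogen-atom donor towards the radicals of step 12 and is later removable with fluoride without touching the alkene.

**Step 3**
Reactants: 3 methyl (2S)-6-(tert-butyldimethylsilyloxy)-2,5,7,8-tetramethylchromane-2-carboxylate
Product: 4 (2S)-6-(tert-butyldimethylsilyloxy)-2,5,7,8-tetramethylchromane-2-carbaldehyde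
Conditions: DIBAL-H (1.1 equiv), toluene, −78 °C; MeOH, aq. Rochelle salt
Reagents that add atoms: none
Why: DIBAL-H half-reduction of an α-alkoxy ester at −78 °C should stop at the aldehyde oxidation level until the aqueous quench; the aryl silyl ether is inert.

**Step 4**
Reactants: 4 (2S)-6-(tert-butyldimethylsilyloxy)-2,5,7,8-tetramethylchromane-2-carbaldehyde; 5 benzyl (triphenylphosphoranylidene)acetate
Product: 6 benzyl (2E)-3-[(2S)-6-(tert-butyldimethylsilyloxy)-2,5,7,8-tetramethylchroman-2-yl]prop-2-enoate
Conditions: toluene, 90 °C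
Reagents that add atoms: none
Why: Wittig olefination with a stabilised ylide adds C2' and the future carboxyl carbon to a non-enolisable aldehyde and should be E-selective, although the geometry is irrelevant after step 5.

**Step 5**
Reactants: 6 benzyl (2E)-3-[(2S)-6-(tert-butyldimethylsilyloxy)-2,5,7,8-tetramethylchroman-2-yl]prop-2-enoate
Product: 7 3-[(2S)-6-(tert-butyldimethylsilyloxy)-2,5,7,8-tetramethylchroman-2-yl]propanoic acid
Conditions: H2 (1 atm), 10% Pd/C, EtOAc, rt
Reagents that add atoms: none
Why: Catalytic hydrogenation saturates the C1'=C2' alkene and hydrogenolyses the benzyl ester in one operation, while the aryl silyl ether and the chroman C–O bond are stable in EtOAc.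

**Step 6**
Reactants: 7 3-[(2S)-6-(tert-butyldimethylsilyloxy)-2,5,7,8-tetramethylchroman-2-yl]propanoic acid
Product: 8 1,3-dioxoisoindolin-2-yl 3-[(2S)-6-(tert-butyldimethylsilyloxy)-2,5,7,8-tetramethylchroman-2-yl]propanoate
Conditions: N-hydroxyphthalimide, DIC, DMAP (cat.), CH2Cl2, rt
Reagents that add atoms: N-hydroxyphthalimide, ON1C(=O)c2ccccc2C1=O
Why: Carbodiimide (Steglich-type) esterification of an unhindered primary acid gives the redox-active ester.

**Step 7**
Reactants: 9 (S)-citronellyl bromide, (6S)-8-bromo-2,6-dimethyloct-2-ene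
Product: 11 (4S)-6-bromo-4-methylhexan-1-ol, via (4S)-6-bromo-4-methylhexanal 10 (not isolated)
Conditions: O3, CH2Cl2/MeOH, −78 °C; then NaBH4, −78 → 0 °C
Reagents that add atoms: ozone, [O-][O+]=O
Why: Ozonolysis with reductive borohydride work-up cleaves the only alkene, the primary bromide is inert to ozone and to NaBH4 at or below 0 °C, and the methyl stereocentre (later C8') is not touched.

**Step 8**
Reactants: 11 (4S)-6-bromo-4-methylhexan-1-ol; 12 2-methylallylmagnesium chloride (methallylmagnesium chloride)
Product: 13 (4R)-4,8-dimethylnon-8-en-1-ol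
Conditions: 12 (2.5 equiv), Li2CuCl4 (5 mol%), THF, −20 °C → rt; aq. NH4Cl
Reagents that add atoms: none
Why: Copper-catalysed (Kochi-type) sp3–sp3 coupling of an allylic Grignard reagent with a primary bromide after the first equivalent has formed the magnesium alkoxide; the methallyl unit is symmetric to allylic transposition, so the 1,1-disubstituted alkene is installed without positional isomers (the descriptor changes to R by CIP ranking only).

**Step 9**
Reactants: 13 (4R)-4,8-dimethylnon-8-en-1-ol
Product: 14 (6R)-9-bromo-2,6-dimethylnon-1-ene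
Conditions: CBr4, PPh3, CH2Cl2, 0 °C
Reagents that add atoms: carbon tetrabromide, BrC(Br)(Br)Br
Why: Appel bromination of a primary alcohol under neutral conditions should leave the acid-sensitive 1,1-disubstituted alkene unisomerised.

**Step 10**
Reactants: 14 (6R)-9-bromo-2,6-dimethylnon-1-ene; 15 (R)-β-butyrolactone, (4R)-4-methyloxetan-2-one
Product: 17 (3R,7S)-3,7,11-trimethyldodec-11-enoic acid, via Grignard reagent 16 (not isolated)
Conditions: Mg, THF, rt → 40 °C; then 15, CuBr·SMe2 (5 mol%), THF/Me2S, −30 → 0 °C; 1 M HCl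
Reagents that add atoms: none
Why: Copper-catalysed SN2 ring opening of the strained β-lactone at C4 (alkyl–oxygen cleavage) by the organocopper derived from the Grignard reagent proceeds with inversion, so the (R)-lactone sets the 3R centre (later C4') and delivers the free acid directly.

**Step 11**
Reactants: 17 (3R,7S)-3,7,11-trimethyldodec-11-enoic acid
Product: 18 1,3-dioxoisoindolin-2-yl (3R,7S)-3,7,11-trimethyldodec-11-enoate
Conditions: N-hydroxyphthalimide, DIC, DMAP (cat.), CH2Cl2, rt
Reagents that add atoms: N-hydroxyphthalimide, ON1C(=O)c2ccccc2C1=O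
Why: Carbodiimide (Steglich-type) esterification; the β-stereocentre is not enolisable and is untouched.

**Step 12**
Reactants: 8 1,3-dioxoisoindolin-2-yl 3-[(2S)-6-(tert-butyldimethylsilyloxy)-2,5,7,8-tetramethylchroman-2-yl]propanoate; 18 1,3-dioxoisoindolin-2-yl (3R,7S)-3,7,11-trimethyldodec-11-enoate
Product: 19 (2R)-6-(tert-butyldimethylsilyloxy)-2,5,7,8-tetramethyl-2-[(4R,8S)-4,8,12-trimethyltridec-12-en-1-yl]chromane
Conditions: 18 (3 equiv), NiCl2·6H2O (20 mol%), 2,2':6',2''-terpyridine (20 mol%), AgNO3 (0.3 equiv), NMP, Mg(+)/RVC(−), undivided cell, constant current, rt; aq. NH4Cl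
Reagents that add atoms: none
Why: Cathodically reduced nickel transfers an electron to each N-acyloxyphthalimide, whose radical anion fragments into phthalimide anion, CO2 and a primary alkyl radical (at C2' from 8, at C3' from 18); one radical is held as alkyl–Ni, the second adds to give a dialkylnickel(III) that reductively eliminates the C2'–C3' bond. The closest known reaction type is the Ni-electrocatalytic doubly decarboxylative coupling of two primary alkyl N-hydroxyphthalimide esters, the reductive counterpart of a mixed Kolbe electrolysis, preferred here because an anodic Kolbe coupling would oxidise the electron-rich chroman. No ring is closed and no stereocentre is created: C2 is quaternary and two carbons from the radical site, and C4' is adjacent to but not part of the radical centre, the tridentate ligand being relied on to suppress β-hydride elimination and reinsertion at the alkylnickel stage that could otherwise scramble C4'. The step needs hetero- over homo-coupling, which is secured statistically by the threefold excess of the more accessible partner 18 and by the expected easy chromatographic removal of the hydrocarbon homodimer of 18 and the more polar bis-chroman. It also needs the radicals to ignore the C12'=C13' alkene and the aromatic ring: the alkene is unactivated, 1,1-disubstituted and nine bonds from C3', and the 6-oxygen is silylated so that it cannot deliver a hydrogen atom to the radicals.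

**Step 13**
Reactants: 19 (2R)-6-(tert-butyldimethylsilyloxy)-2,5,7,8-tetramethyl-2-[(4R,8S)-4,8,12-trimethyltridec-12-en-1-yl]chromane
Product: 20 (2R)-2,5,7,8-tetramethyl-2-[(4R,8S)-4,8,12-trimethyltridec-12-en-1-yl]chroman-6-ol
Conditions: TBAF, THF, 0 °C → rt, Ar; aq. NH4Cl
Reagents that add atoms: none
Why: Fluoride-mediated desilylation of an aryl silyl ether is mild enough to leave the alkene and all three stereocentres untouched; argon prevents air oxidation of the electron-rich phenolate.

**Compound list**

1 | (S)-Trolox, (2S)-6-hydroxy-2,5,7,8-tetramethylchromane-2-carboxylic acid | OC(=O)[C@]1(C)CCc2c(C)c(O)c(C)c(C)c2O1 | starting material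
2 | methyl (2S)-6-hydroxy-2,5,7,8-tetramethylchromane-2-carboxylate | COC(=O)[C@]1(C)CCc2c(C)c(O)c(C)c(C)c2O1 | intermediate
3 | methyl (2S)-6-(tert-butyldimethylsilyloxy)-2,5,7,8-tetramethylchromane-2-carboxylate | COC(=O)[C@]1(C)CCc2c(C)c(O[Si](C)(C)C(C)(C)C)c(C)c(C)c2O1 | intermediate
4 | (2S)-6-(tert-butyldimethylsilyloxy)-2,5,7,8-tetramethylchromane-2-carbaldehyde | O=C[C@]1(C)CCc2c(C)c(O[Si](C)(C)C(C)(C)C)c(C)c(C)c2O1 | intermediate
5 | benzyl (triphenylphosphoranylidene)acetate | O=C(OCc1ccccc1)C=P(c1ccccc1)(c1ccccc1)c1ccccc1 | starting material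
6 | benzyl (2E)-3-[(2S)-6-(tert-butyldimethylsilyloxy)-2,5,7,8-tetramethylchroman-2-yl]prop-2-enoate | O=C(OCc1ccccc1)/C=C/[C@]1(C)CCc2c(C)c(O[Si](C)(C)C(C)(C)C)c(C)c(C)c2O1 | intermediate
7 | 3-[(2S)-6-(tert-butyldimethylsilyloxy)-2,5,7,8-tetramethylchroman-2-yl]propanoic acid | OC(=O)CC[C@]1(C)CCc2c(C)c(O[Si](C)(C)C(C)(C)C)c(C)c(C)c2O1 | intermediate
8 | 1,3-dioxoisoindolin-2-yl 3-[(2S)-6-(tert-butyldimethylsilyloxy)-2,5,7,8-tetramethylchroman-2-yl]propanoate | O=C(CC[C@]1(C)CCc2c(C)c(O[Si](C)(C)C(C)(C)C)c(C)c(C)c2O1)ON1C(=O)c2ccccc2C1=O | intermediate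
9 | (S)-citronellyl bromide, (6S)-8-bromo-2,6-dimethyloct-2-ene | BrCC[C@@H](C)CCC=C(C)C | starting material
10 | (4S)-6-bromo-4-methylhexanal | BrCC[C@@H](C)CCC=O | intermediate (not isolated)
11 | (4S)-6-bromo-4-methylhexan-1-ol | BrCC[C@@H](C)CCCO | intermediate
12 | 2-methylallylmagnesium chloride | C=C(C)C[Mg]Cl | starting material
13 | (4R)-4,8-dimethylnon-8-en-1-ol | C=C(C)CCC[C@@H](C)CCCO | intermediate
14 | (6R)-9-bromo-2,6-dimethylnon-1-ene | C=C(C)CCC[C@@H](C)CCCBr | intermediate
15 | (R)-β-butyrolactone, (4R)-4-methyloxetan-2-one | C[C@@H]1CC(=O)O1 | starting material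
16 | [(4R)-4,8-dimethylnon-8-en-1-yl]magnesium bromide | C=C(C)CCC[C@@H](C)CCC[Mg]Br | intermediate (not isolated)
17 | (3R,7S)-3,7,11-trimethyldodec-11-enoic acid | C=C(C)CCC[C@@H](C)CCC[C@@H](C)CC(=O)O | intermediate
18 | 1,3-dioxoisoindolin-2-yl (3R,7S)-3,7,11-trimethyldodec-11-enoate | C=C(C)CCC[C@@H](C)CCC[C@@H](C)CC(=O)ON1C(=O)c2ccccc2C1=O | intermediate
19 | (2R)-6-(tert-butyldimethylsilyloxy)-2,5,7,8-tetramethyl-2-[(4R,8S)-4,8,12-trimethyltridec-12-en-1-yl]chromane | C=C(C)CCC[C@@H](C)CCC[C@@H](C)CCC[C@]1(C)CCc2c(C)c(O[Si](C)(C)C(C)(C)C)c(C)c(C)c2O1 | intermediate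
20 | (2R)-2,5,7,8-tetramethyl-2-[(4R,8S)-4,8,12-trimethyltridec-12-en-1-yl]chroman-6-ol | C=C(C)CCC[C@@H](C)CCC[C@@H](C)CCC[C@]1(C)CCc2c(C)c(O)c(C)c(C)c2O1 | target

**Step count**

Total steps: 13. Longest linear sequence: 8 steps (steps 1–6, 12 and 13, from 1); the chain half takes 5 steps (7–11) before the union.

**Steps most likely to fail**

Step 12. What may go wrong: indiscriminate pairing of the two primary radicals at nickel (homodimerisation of either ester), together with reduction of the radicals to the alkanes, so that little cross-coupled product forms. The fallback replaces the coupling of two electrophiles by a preformed nucleophile plus one radical precursor. It sets out from aldehyde 4, uses ester 18 unchanged, and returns to the route at 19. Wittig methylenation of 4 (Ph3P=CH2, THF) should give (2S)-6-(tert-butyldimethylsilyloxy)-2,5,7,8-tetramethyl-2-vinylchromane F1. Hydroboration with 9-BBN gives the B-alkyl-9-borabicyclononane F2, which is oxidised in the same flask (NaOH, H2O2) to the 2-(chroman-2-yl)ethanol F3. Appel bromination gives the 2-(2-bromoethyl)chromane F4. Magnesium insertion gives the Grignard reagent F5, and ZnCl2 (0.5 equiv) converts it into the dialkylzinc F6. A Ni-catalysed decarboxylative Negishi alkyl–alkyl coupling of F6 with 18 (NiCl2·glyme, 2,2'-bipyridine, THF/DMF, rt) then forms the same C2'–C3' bond and delivers 19.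

Step 10. What may go wrong: attack of the organometallic at the lactone carbonyl (acyl–oxygen cleavage), or deprotonation and β-elimination of the lactone to crotonate, instead of SN2 opening at C4. The fallback sets the C4' centre by catalyst control instead of by chiral-pool displacement. It sets out from bromide 14 (through Grignard reagent 16, prepared in Et2O) and returns at 17. Copper-catalysed asymmetric conjugate addition of 16 to methyl (E)-but-2-enoate (CuI, Tol-BINAP, t-BuOMe, −40 °C, ligand antipode chosen on a model Grignard so that the 3R centre results) should give methyl (3R,7S)-3,7,11-trimethyldodec-11-enoate F7. Saponification (LiOH, THF/H2O) gives 17.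

Step 8. What may go wrong: slow displacement on the magnesium bromoalkoxide, with intramolecular O-alkylation or Wurtz-type self-coupling of the allylic Grignard reagent consuming the material. The fallback removes the free hydroxyl from the coupling by reversing the order and relying on chemoselective oxidative cleavage. It sets out from 9 and returns at 13. Compound 9 is coupled first with 12 (Li2CuCl4 cat., THF) to give (6R)-2,6,10-trimethylundeca-1,9-diene F8. mCPBA (1.0 equiv, CH2Cl2, −20 °C) should epoxidise the more electron-rich trisubstituted alkene to 3-[(3R)-3,7-dimethyloct-7-en-1-yl]-2,2-dimethyloxirane F9. Periodic acid (HIO4·2H2O, THF/H2O, 0 °C) cleaves the epoxide to (4R)-4,8-dimethylnon-8-enal F10, and NaBH4 (MeOH, 0 °C) reduces it to 13.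

**Further compounds**

F1 | step 12 | (2S)-6-(tert-butyldimethylsilyloxy)-2,5,7,8-tetramethyl-2-vinylchromane | C=C[C@]1(C)CCc2c(C)c(O[Si](C)(C)C(C)(C)C)c(C)c(C)c2O1
F2 | step 12 | 9-{2-[(2R)-6-(tert-butyldimethylsilyloxy)-2,5,7,8-tetramethylchroman-2-yl]ethyl}-9-borabicyclo[3.3.1]nonane | C1CC2CCCC(C1)B2CC[C@]1(C)CCc2c(C)c(O[Si](C)(C)C(C)(C)C)c(C)c(C)c2O1
F3 | step 12 | 2-[(2S)-6-(tert-butyldimethylsilyloxy)-2,5,7,8-tetramethylchroman-2-yl]ethan-1-ol | OCC[C@]1(C)CCc2c(C)c(O[Si](C)(C)C(C)(C)C)c(C)c(C)c2O1
F4 | step 12 | (2S)-2-(2-bromoethyl)-6-(tert-butyldimethylsilyloxy)-2,5,7,8-tetramethylchromane | BrCC[C@]1(C)CCc2c(C)c(O[Si](C)(C)C(C)(C)C)c(C)c(C)c2O1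
F5 | step 12 | {2-[(2S)-6-(tert-butyldimethylsilyloxy)-2,5,7,8-tetramethylchroman-2-yl]ethyl}magnesium bromide | Br[Mg]CC[C@]1(C)CCc2c(C)c(O[Si](C)(C)C(C)(C)C)c(C)c(C)c2O1
F6 | step 12 | bis{2-[(2S)-6-(tert-butyldimethylsilyloxy)-2,5,7,8-tetramethylchroman-2-yl]ethyl}zinc | C(C[C@]1(C)CCc2c(C)c(O[Si](C)(C)C(C)(C)C)c(C)c(C)c2O1)[Zn]CC[C@]1(C)CCc2c(C)c(O[Si](C)(C)C(C)(C)C)c(C)c(C)c2O1
F7 | step 10 | methyl (3R,7S)-3,7,11-trimethyldodec-11-enoate | C=C(C)CCC[C@@H](C)CCC[C@@H](C)CC(=O)OC
F8 | step 8 | (6R)-2,6,10-trimethylundeca-1,9-diene | C=C(C)CCC[C@@H](C)CCC=C(C)C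
F9 | step 8 | 3-[(3R)-3,7-dimethyloct-7-en-1-yl]-2,2-dimethyloxirane (epimers at the oxirane carbon) | C=C(C)CCC[C@@H](C)CCC1OC1(C)C
F10 | step 8 | (4R)-4,8-dimethylnon-8-enal | C=C(C)CCC[C@@H](C)CCC=O
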